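**Plan**

- Ring numbering used in the text: C1 ketone, C2=C3, C4 carbinol carbon (hexadecyl), C5 the CH carrying ester carbon C6 (the IUPAC names below number the ring differently).
- Retrosynthesis: the O–Si bond at C4 and the C2=C3 unsaturation are taken back first, then the ring is cut at C2–C3 and at C4–C5 in one formal (3+2) disconnection.
- Enabling feature: C5–C1–C2 with C6 is an acetoacetate unit (used as a siloxyvinyl diazoacetate), and C3–C4 is the silyl enol ether of a methyl ketone whose oxygen-bearing carbon becomes the quaternary C4.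
- Forward: methyl acetoacetate 1 → diazo ester 2 → enoldiazoacetate 3; octadecan-2-one 4 → enol ether 5; rhodium-catalysed annulation of 3 and 5 builds the only ring (6); unmasking (7), α′-selenenylation (8), selenoxide elimination (via 9 to 10) and desilylation give 11.
- Stereochemistry: C4 comes from the chiral dirhodium carboxylate in the ring closure; C5 is an epimerisable keto ester carbon that settles under control of C4 as (1R,5R), ester trans to hexadecyl.

Key step: step 4

Assumption 1: the sense of induction of the catalyst is not known in advance; the Rh2(PTAD)4 enantiomer that gives the (5R) adduct is chosen by trial.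
Assumption 2: C5 of the target is configurationally labile, and the (1R,5R) isomer (ester trans to hexadecyl, cis to the hydrogen-bonding hydroxyl) is taken to be the thermodynamically preferred epimer.

**Route**

Step 1
Reactants: 1 methyl acetoacetate
Product: 2 methyl 2-diazo-3-oxobutanoate
Conditions: p-ABSA (1.05 equiv), Et3N, MeCN, 0 °C → rt
Reagents that add atoms: 4-acetamidobenzenesulfonyl azide (p-ABSA), CC(=O)Nc1ccc(cc1)S(=O)(=O)N=[N+]=[N-]
Why: Regitz diazo transfer from a sulfonyl azide to the doubly activated methylene of a β-keto ester is routine and leaves the ester untouched.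

Step 2
Reactants: 2 methyl 2-diazo-3-oxobutanoate
Product: 3 methyl 3-(tert-butyldimethylsilyloxy)-2-diazobut-3-enoate
Conditions: TBSOTf (1.1 equiv), Et3N, CH2Cl2, 0 °C
Reagents that add atoms: tert-butyldimethylsilyl trifluoromethanesulfonate (TBSOTf), CC(C)(C)[Si](C)(C)OS(=O)(=O)C(F)(F)F
Why: The acetyl methyl is the only enolisable position, so soft enolisation with silyl triflate and amine gives the O-silyl enol ether (the standard preparation of siloxyvinyl diazoacetates) without affecting the diazo group.

Step 3
Reactants: 4 octadecan-2-one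
Product: 5 tert-butyldimethyl(octadec-1-en-2-yloxy)silane
Conditions: LDA (1.1 equiv, commercial solution), THF, −78 °C, ketone added slowly; TBSOTf, −78 → 0 °C; filtration through Et3N-deactivated silica
Reagents that add atoms: tert-butyldimethylsilyl trifluoromethanesulfonate (TBSOTf), CC(C)(C)[Si](C)(C)OS(=O)(=O)C(F)(F)F
Why: Kinetic deprotonation of a methyl ketone with LDA at −78 °C removes a methyl proton, and O-silylation of the terminal lithium enolate gives the 2-siloxy-1-alkene (kinetic silyl enol ether formation).

Step 4
Reactants: 3 methyl 3-(tert-butyldimethylsilyloxy)-2-diazobut-3-enoate, 5 tert-butyldimethyl(octadec-1-en-2-yloxy)silane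
Product: 6 methyl (5R)-2,5-bis(tert-butyldimethylsilyloxy)-5-hexadecylcyclopent-1-ene-1-carboxylate
Conditions: Rh2(PTAD)4 (1 mol %, antipode giving the (5R) adduct), 4 Å MS, CH2Cl2, −40 → 0 °C, 3 (1.5 equiv) added by syringe pump to 5 and catalyst
Reagents that add atoms: none
Why: Proposed new method: Rhodium(II) expels dinitrogen from 3 to give an electrophilic enol-carbene in which the siloxy group screens the carbene carbon, so the CH2 terminus of the electron-rich 1,1-disubstituted enol ether 5 should add to the vinylogous CH2 (ring bond C2–C3) and leave a tertiary silyloxycarbenium ion at C4 linked to a vinyl–rhodium centre at C5. The closest known reaction types are the dirhodium-catalysed asymmetric formal (3+2) annulation of vinylcarbenes with alkyl vinyl ethers and the vinylogous addition of silyl enol ethers to siloxyvinylcarbenes; closure onto a ketone-derived silyl enol ether to make a quaternary carbinol is the untested part. The cyclopentene ring closes by attack of C5 on the oxocarbenium carbon C4, formally a 5-(enolendo)-exo-trig process that is feasible here because the reacting electrons are those of the in-plane C5–Rh σ bond and not of the enol π bond, and this releases the catalyst. The only new stereocentre, C4, is set in that ring closure by the chiral phthalimido-carboxylate pocket of the catalyst, which holds the tethered oxocarbenium ion so that one of its faces meets the metal-bound carbon. The step needs vinylogous rather than carbenoid attack (no cyclopropane) and C–C closure rather than a 1,4-shift of the siloxy group to an acyclic alkynoate or loss of silyl from the carbenium ion; the unsubstituted vinyl terminus, the bulky siloxy group on the carbene, the polar non-coordinating solvent and the bulky tert-butyldimethylsilyl group on the carbenium oxygen are the features relied on. Since the acetoacetate unit stays masked as its silyl enol ether throughout, the C4 oxygen cannot be lost by β-elimination under the reaction conditions.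

Step 5
Reactants: 6 methyl (5R)-2,5-bis(tert-butyldimethylsilyloxy)-5-hexadecylcyclopent-1-ene-1-carboxylate
Product: 7 methyl (2R)-2-(tert-butyldimethylsilyloxy)-2-hexadecyl-5-oxocyclopentane-1-carboxylate (C1 epimers plus enol form)
Conditions: TBAF (1.05 equiv), AcOH (1.05 equiv), THF, −40 → 0 °C
Reagents that add atoms: none
Why: Fluoride cleaves the Si–O bond of the β-siloxy acrylate (a vinylogous silyl ester with a stabilised enolate as leaving group) much faster than that of the hindered tertiary alkyl silyl ether, and the acetic acid buffer protonates the enolate at once so that it cannot expel the β-siloxy group at C4 (chemoselective desilylation of a silyl enol ether).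

Step 6
Reactants: 7 methyl (2R)-2-(tert-butyldimethylsilyloxy)-2-hexadecyl-5-oxocyclopentane-1-carboxylate
Product: 8 methyl (2R)-2-(tert-butyldimethylsilyloxy)-2-hexadecyl-5-oxo-4-(phenylselanyl)cyclopentane-1-carboxylate (diastereomer mixture)
Conditions: LDA (2.2 equiv), THF, −78 → −20 °C; PhSeCl (1.05 equiv), −78 °C; AcOH quench at −78 °C
Reagents that add atoms: phenylselenenyl chloride (PhSeCl), Cl[Se]c1ccccc1
Why: The dianion of a cyclic β-keto ester reacts with electrophiles at its more reactive α′ carbon (ring C2), so selenenylation with PhSeCl places selenium on the side of the ketone remote from the ester, and the low temperature is meant to keep the enolate from expelling the β-siloxy group (dianion α′-selenenylation).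

Step 7
Reactants: 8 methyl (2R)-2-(tert-butyldimethylsilyloxy)-2-hexadecyl-5-oxo-4-(phenylselanyl)cyclopentane-1-carboxylate
Product: 10 methyl (5R)-5-(tert-butyldimethylsilyloxy)-5-hexadecyl-2-oxocyclopent-3-ene-1-carboxylate, via selenoxide 9 (not isolated)
Conditions: 30% aq. H2O2, pyridine, CH2Cl2, 0 °C → rt
Reagents that add atoms: none
Why: Oxidation at selenium gives the selenoxide, which undergoes syn elimination at or below room temperature toward the only available β-hydrogens, those on ring C3, and so installs the C2=C3 double bond (selenoxide elimination), while the quaternary C4 is not touched.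

Step 8
Reactants: 10 methyl (5R)-5-(tert-butyldimethylsilyloxy)-5-hexadecyl-2-oxocyclopent-3-ene-1-carboxylate
Product: 11 methyl (1R,5R)-5-hexadecyl-5-hydroxy-2-oxocyclopent-3-ene-1-carboxylate (CNP0277713.1)
Conditions: 48% aq. HF, MeCN, 0 °C → rt, polypropylene vessel
Reagents that add atoms: none
Why: Acidic fluoride desilylation cleaves the tertiary silyl ether without forming the C4 alkoxide (whose retro-aldol opening would racemise C4) and without ionisation at C4, which the electron-poor enone disfavours, and the enolisable keto ester carbon C5 then settles under substrate control from C4 with the ester trans to hexadecyl and cis to the hydrogen-bonding hydroxyl, i.e. (1R,5R).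

**Compound list**

1 | methyl acetoacetate (methyl 3-oxobutanoate) | CC(=O)CC(=O)OC | starting material
2 | methyl 2-diazo-3-oxobutanoate | CC(=O)C(=[N+]=[N-])C(=O)OC | intermediate
3 | methyl 3-(tert-butyldimethylsilyloxy)-2-diazobut-3-enoate | COC(=O)C(=[N+]=[N-])C(=C)O[Si](C)(C)C(C)(C)C | intermediate
4 | octadecan-2-one | CCCCCCCCCCCCCCCCC(C)=O | starting material
5 | tert-butyldimethyl(octadec-1-en-2-yloxy)silane | C=C(CCCCCCCCCCCCCCCC)O[Si](C)(C)C(C)(C)C | intermediate
6 | methyl (5R)-2,5-bis(tert-butyldimethylsilyloxy)-5-hexadecylcyclopent-1-ene-1-carboxylate | CCCCCCCCCCCCCCCC[C@@]1(O[Si](C)(C)C(C)(C)C)CCC(O[Si](C)(C)C(C)(C)C)=C1C(=O)OC | intermediate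
7 | methyl (2R)-2-(tert-butyldimethylsilyloxy)-2-hexadecyl-5-oxocyclopentane-1-carboxylate (C1 epimers and enol form) | CCCCCCCCCCCCCCCC[C@@]1(O[Si](C)(C)C(C)(C)C)CCC(=O)C1C(=O)OC | intermediate
8 | methyl (2R)-2-(tert-butyldimethylsilyloxy)-2-hexadecyl-5-oxo-4-(phenylselanyl)cyclopentane-1-carboxylate (diastereomers at C1 and C4) | CCCCCCCCCCCCCCCC[C@@]1(O[Si](C)(C)C(C)(C)C)CC([Se]c2ccccc2)C(=O)C1C(=O)OC | intermediate
9 | methyl (2R)-2-(tert-butyldimethylsilyloxy)-2-hexadecyl-5-oxo-4-(phenylseleninyl)cyclopentane-1-carboxylate | CCCCCCCCCCCCCCCC[C@@]1(O[Si](C)(C)C(C)(C)C)CC([Se](=O)c2ccccc2)C(=O)C1C(=O)OC | intermediate (not isolated)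
10 | methyl (5R)-5-(tert-butyldimethylsilyloxy)-5-hexadecyl-2-oxocyclopent-3-ene-1-carboxylate (C1 epimers) | CCCCCCCCCCCCCCCC[C@@]1(O[Si](C)(C)C(C)(C)C)C=CC(=O)C1C(=O)OC | intermediate
11 | methyl (1R,5R)-5-hexadecyl-5-hydroxy-2-oxocyclopent-3-ene-1-carboxylate | CCCCCCCCCCCCCCCC[C@@]1(O)C=CC(=O)[C@@H]1C(=O)OC | target

**Step count and risks**

Total step count: 8. Longest linear sequence: 7 steps (steps 1, 2, 4, 5, 6, 7, 8 from methyl acetoacetate).

Step 4 (proposed new method). The zwitterion may fail to close and instead collapse by a 1,4-shift of the siloxy group to an acyclic alkynoate or by loss of silyl. The enol ether may also add at the carbene carbon (cyclopropanation), or the closure may proceed with poor facial selectivity. The fallback uses known chemistry, sets out from 4 and comes back at 11, forming the same two ring bonds one after the other. The kinetic lithium enolate of 4 (LDA, THF, −78 °C) is alkylated with methyl (E)-4-bromo-3-methoxybut-2-enoate to give methyl (2E)-3-methoxy-6-oxodocos-2-enoate F1 (C2–C3 bond). Aqueous HCl in THF hydrolyses the enol ether to methyl 3,6-dioxodocosanoate F2. Paal–Knorr cyclodehydration (cat. TsOH, toluene, reflux) gives methyl 2-(5-hexadecylfuran-2-yl)acetate F3. Oxidative opening of the furan (mCPBA, CH2Cl2, 0 °C) gives methyl (4Z)-3,6-dioxodocos-4-enoate F4. Its keto ester methylene then adds to the hexadecyl ketone in an intramolecular aldol reaction (cat. Et3N, CH2Cl2, 0 °C; C4–C5 bond), which cannot be followed by dehydration, and should give racemic methyl (1R*,5R*)-5-hexadecyl-5-hydroxy-2-oxocyclopent-3-ene-1-carboxylate F5. Preparative HPLC on a chiral stationary phase then delivers 11.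

Step 6. While the dianion is generated, the enolate may expel the β-siloxy group at C4 (loss of the carbinol oxygen and of the stereocentre), or selenium may enter twice. The fallback sets out from 6 and comes back at 10, keeping the keto ester masked until C2=C3 exists. LDA in the presence of TMSCl (THF, −78 °C, in situ quench) removes a C2 proton of 6 and silylates the ester oxygen, as in the second stage of a Chan-type diene synthesis. This gives (5R)-2,5-bis(tert-butyldimethylsilyloxy)-5-hexadecyl-1-[methoxy(trimethylsilyloxy)methylidene]cyclopent-2-ene F6. Saegusa–Ito oxidation (Pd(OAc)2, MeCN, rt) gives methyl (5R)-2,5-bis(tert-butyldimethylsilyloxy)-5-hexadecylcyclopenta-1,3-diene-1-carboxylate F7. Buffered fluoride (TBAF/AcOH, THF, −40 °C) then unmasks the keto ester to give 10, at a stage where loss of the C4 oxygen would require a cyclopentadienone.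

Step 8. Cleavage of the hindered tertiary silyl ether may stall, and forcing it with basic fluoride would form the C4 alkoxide, whose retro-aldol opening and reclosure would erode the enantiomeric purity. The fallback sets out from 4 and comes back at 11, carrying the C4 oxygen as a triethylsilyl ether that dilute acid removes. LDA then TESCl (THF, −78 °C) gives triethyl(octadec-1-en-2-yloxy)silane F8. Annulation with 3 under the conditions of step 4 gives methyl (5R)-2-(tert-butyldimethylsilyloxy)-5-hexadecyl-5-(triethylsilyloxy)cyclopent-1-ene-1-carboxylate F9. Buffered fluoride at −40 °C gives methyl (2R)-2-hexadecyl-5-oxo-2-(triethylsilyloxy)cyclopentane-1-carboxylate F10. Dianion selenenylation gives methyl (2R)-2-hexadecyl-5-oxo-4-(phenylselanyl)-2-(triethylsilyloxy)cyclopentane-1-carboxylate F11. Oxidation with H2O2/pyridine via methyl (2R)-2-hexadecyl-5-oxo-4-(phenylseleninyl)-2-(triethylsilyloxy)cyclopentane-1-carboxylate F12 gives methyl (5R)-5-hexadecyl-2-oxo-5-(triethylsilyloxy)cyclopent-3-ene-1-carboxylate F13. AcOH/THF/H2O at rt then gives 11.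

**Further compounds**

F1 | step 4 | methyl (2E)-3-methoxy-6-oxodocos-2-enoate | CCCCCCCCCCCCCCCCC(=O)CC/C(OC)=C\C(=O)OC
F2 | step 4 | methyl 3,6-dioxodocosanoate | CCCCCCCCCCCCCCCCC(=O)CCC(=O)CC(=O)OC
F3 | step 4 | methyl 2-(5-hexadecylfuran-2-yl)acetate | CCCCCCCCCCCCCCCCc1ccc(CC(=O)OC)o1
F4 | step 4 | methyl (4Z)-3,6-dioxodocos-4-enoate | CCCCCCCCCCCCCCCCC(=O)/C=C\C(=O)CC(=O)OC
F5 | step 4 | racemic methyl (1R*,5R*)-5-hexadecyl-5-hydroxy-2-oxocyclopent-3-ene-1-carboxylate | CCCCCCCCCCCCCCCCC1(O)C=CC(=O)C1C(=O)OC
F6 | step 6 | (5R)-2,5-bis(tert-butyldimethylsilyloxy)-5-hexadecyl-1-[methoxy(trimethylsilyloxy)methylidene]cyclopent-2-ene | CCCCCCCCCCCCCCCC[C@@]1(O[Si](C)(C)C(C)(C)C)CC=C(O[Si](C)(C)C(C)(C)C)C1=C(OC)O[Si](C)(C)C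
F7 | step 6 | methyl (5R)-2,5-bis(tert-butyldimethylsilyloxy)-5-hexadecylcyclopenta-1,3-diene-1-carboxylate | CCCCCCCCCCCCCCCC[C@@]1(O[Si](C)(C)C(C)(C)C)C=CC(O[Si](C)(C)C(C)(C)C)=C1C(=O)OC
F8 | step 8 | triethyl(octadec-1-en-2-yloxy)silane | C=C(CCCCCCCCCCCCCCCC)O[Si](CC)(CC)CC
F9 | step 8 | methyl (5R)-2-(tert-butyldimethylsilyloxy)-5-hexadecyl-5-(triethylsilyloxy)cyclopent-1-ene-1-carboxylate | CCCCCCCCCCCCCCCC[C@@]1(O[Si](CC)(CC)CC)CCC(O[Si](C)(C)C(C)(C)C)=C1C(=O)OC
F10 | step 8 | methyl (2R)-2-hexadecyl-5-oxo-2-(triethylsilyloxy)cyclopentane-1-carboxylate | CCCCCCCCCCCCCCCC[C@@]1(O[Si](CC)(CC)CC)CCC(=O)C1C(=O)OC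
F11 | step 8 | methyl (2R)-2-hexadecyl-5-oxo-4-(phenylselanyl)-2-(triethylsilyloxy)cyclopentane-1-carboxylate | CCCCCCCCCCCCCCCC[C@@]1(O[Si](CC)(CC)CC)CC([Se]c2ccccc2)C(=O)C1C(=O)OC
F12 | step 8 | methyl (2R)-2-hexadecyl-5-oxo-4-(phenylseleninyl)-2-(triethylsilyloxy)cyclopentane-1-carboxylate | CCCCCCCCCCCCCCCC[C@@]1(O[Si](CC)(CC)CC)CC([Se](=O)c2ccccc2)C(=O)C1C(=O)OC
F13 | step 8 | methyl (5R)-5-hexadecyl-2-oxo-5-(triethylsilyloxy)cyclopent-3-ene-1-carboxylate | CCCCCCCCCCCCCCCC[C@@]1(O[Si](CC)(CC)CC)C=CC(=O)C1C(=O)OC
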